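The west run and the north-east run are what I have for judging four new flasks, and I read them as one curve in percent of the charge.

| flask | substrate | temperature | remark | time |
|---|---|---|---|---|
| west | 0.043 M | 15 °C | run made earlier |  |
| north-east | 0.37 M | 59 °C | run made earlier |  |
| Monday's | 0.030 M | −5 °C |  | 8.0 h |
| Thursday's | 0.30 M | 15 °C |  | 8.0 h |
| Friday's | 0.10 M | 35 °C |  | 8.0 h |
| Sunday's | 0.050 M | 75 °C |  | 8.0 h |

- west (time / h: target / %): 1.00: 6.5; 2.50: 14.3; 6.00: 24.9; 15.0: 35.9
- north-east (time / min: target / %): 12.0: 35.0; 40.0: 34.9; 80.0: 35.3; 120: 35.2

(each reading ± 0.5 percentage points)

1. all flasks from highest to lowest amount of target, in percent of the substrate charged, at 8.0 h (Monday's / Thursday's / Friday's / Sunday's)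
2. the amount of target, in percent of the substrate charged of the flask you put first, at 8.0 h
3. the amount of target, in percent of the substrate charged of the flask you put last, at 8.0 h



North-east stands at a plateau of 35.1% from its first reading, and west climbs towards a similar height, although the charges differ by the factor 8.60. So I assume that the percent curve ignores the charge. Target rises to a ceiling S, and its gap to S shrinks exponentially. The first way to west's last reading borrows S from north-east and takes the rate from the 6.00 h reading, which foretells 33.5% at 15.0 h. The second way is the reading itself, 35.9%, higher by 2.4 percentage points against a scatter of 0.5 points. So the borrowed ceiling cheats, and, with the charge ignored as assumed, S differs between the two temperatures.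

Solving west's two late readings for S, pass by pass, gives 37.6%, 38.5%, 38.8% and 38.9%. The clock τ, the time in which the gap shrinks by the factor e, is then 5.86 h. The unused 1.00 h reading checks this: the curve gives 6.10%, and west read 6.5%.

Thursday's shares west's temperature, so with the charge ignored it should hold 28.9% of target. North-east's first reading already stands on the plateau, so at least 3 clocks had passed, since otherwise it would lie 1.7 points low. That makes its clock at most 4.00 min. With a constant factor per degree, a step of the size from 15 °C to 35 °C changes τ by at least 7.65. Friday's clock is then at most 0.766 h, well inside 8.0 h, and Sunday's, hotter than north-east, is shorter still. Both reach their ceilings, which I draw straight through the two known ones: 37.2% for Friday's and 33.7% for Sunday's. Monday's clock is at least 44.9 h, which on the same straight line for its ceiling gives at most 6.63% of target. I commit to Friday's over Sunday's, then Thursday's, then Monday's.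

The forecast, which says the west run “fits 2 substrate ⇌ target better than first-order reversible”, gives Thursday's > Friday's > Monday's > Sunday's, with 67% first and 4.9% last, and so parts from my reckoning.

The flasks give Friday's > Sunday's > Thursday's > Monday's, with 37.1% first and 3.01% last.

    substrate → target (k = 0.0130 min⁻¹, Ea = 91.0 kJ mol⁻¹)
    substrate → side product (k = 0.0220 min⁻¹, Ea = 94.0 kJ mol⁻¹)
    (constants at 35 °C)

S is the selectivity of these two parallel steps. Thursday's has not come to rest: τ leaves 25.5% of the substrate at 8.00 h, and the flask holds 26%. Monday's recipe at 20 °C, on the clock shortened per degree, leaves at most 10.3% of the substrate, and that neighbour holds 7.21%. Friday's has converted >99.9%, and ten times the time leaves its target unchanged. Monday's own target climbs to 21.9% at 80.0 h. For Thursday's, S and τ give 38.9% of target at 80.0 h, where the flask holds 39.1%.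

The data come from a simulation for an exercise, and the scatter is random.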